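**Retrosynthetic overview**

1. After removal of one aryl silyl ether, ring A (the 2-acyl-3,5-dihydroxycyclohexadienone) is cut at two C–C bonds: butanoyl-bearing carbon to ring C=O carbon, and quaternary carbon to the C(OH) carbon on the benzyl side. This gives a three-carbon ketone α,α′-unit and a three-carbon 2-benzylmalonyl unit.
2. Enabling features: (a) ring B has a free OH ortho to the CH2 bridge, so the malonyl unit can be carried as a 3,4-dihydrocoumarin (ring D) whose aryl ester is the second acyl donor and releases the phenol on closure; (b) the prenyl CH2 on the quaternary carbon is allylic and can share a six-membered ring with the butanoyl enol oxygen, so the nucleophile is carried one oxidation level up as a 2,3-dihydro-4H-pyran-4-one (ring C). Its only enolisable carbon is the future quaternary carbon, and its allylic C–O stereocentre directs the first acylation.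
3. Ring C comes from an Evans syn-aldol, Weinreb ketone synthesis and cycloisomerisation; ring D from a three-component condensation of aspidinol, formaldehyde and Meldrum's acid.
4. Order of ring formation: ring B (bought as the triol), ring C (step 4), ring D (step 7), ring A (step 10, with opening of rings C and D).

Key step: step 10

Assumption: the target is handled as the drawn 3,5-dihydroxycyclohexa-2,5-dienone tautomer, in which its stereocentre is R; paraformaldehyde is entered as formaldehyde.

**Route**

Step 1
Reactants: 1 (4R)-4-benzyl-3-propanoyl-1,3-oxazolidin-2-one; 2 3-methylbut-2-enal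
Product: 3 (4R)-4-benzyl-3-[(2R,3S)-3-hydroxy-2,5-dimethylhex-4-enoyl]-1,3-oxazolidin-2-one
Conditions: Bu2BOTf, i-Pr2NEt, CH2Cl2, −78 → 0 °C; pH 7 buffer, MeOH, H2O2
Reagents that add atoms: none
Why: Evans syn-aldol reaction, in which the Z boron enolate reacts through a chair transition state on the face away from the benzyl group of the (R)-auxiliary, which should set the carbinol carbon as S (the later relay centre) and the methyl-bearing carbon as R.

Step 2
Reactants: 3 (4R)-4-benzyl-3-[(2R,3S)-3-hydroxy-2,5-dimethylhex-4-enoyl]-1,3-oxazolidin-2-one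
Product: 4 (2R,3S)-3-hydroxy-N-methoxy-N,2,5-trimethylhex-4-enamide
Conditions: MeNH(OMe)·HCl, AlMe3, CH2Cl2, −20 → 0 °C
Reagents that add atoms: N,O-dimethylhydroxylamine hydrochloride, CNOC.Cl
Why: Weinreb amide formation by aluminium-amide transamidation of the β-hydroxy imide, which should cleave the exocyclic acyl group without touching either stereocentre.

Step 3
Reactants: 4 (2R,3S)-3-hydroxy-N-methoxy-N,2,5-trimethylhex-4-enamide; 5 pent-1-yne
Product: 6 (4S,5R)-4-hydroxy-2,5-dimethylundec-2-en-7-yn-6-one
Conditions: 5, n-BuLi (3 equiv of acetylide), THF, −78 → 0 °C; aq NH4Cl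
Reagents that add atoms: none
Why: Weinreb ketone synthesis, in which the chelated tetrahedral adduct of the lithium acetylide should prevent over-addition and the β-alkoxide is tolerated.

Step 4
Reactants: 6 (4S,5R)-4-hydroxy-2,5-dimethylundec-2-en-7-yn-6-one
Product: 7 (2S,3R)-3-methyl-2-(2-methylprop-1-en-1-yl)-6-propyl-2,3-dihydro-4H-pyran-4-one
Conditions: Ph3PAuCl (5 mol %), AgOTf (5 mol %), CH2Cl2, rt
Reagents that add atoms: none
Why: Cycloisomerisation in which monovalent gold activates the ynone alkyne for 6-endo-dig attack by the β-hydroxyl (intramolecular oxa-Michael addition), so the carbinol stereocentre is carried over unchanged into ring C.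

Step 5
Reactants: 8 2-methylbenzene-1,3,5-triol; 9 butanoyl chloride
Product: 10 1-(2,4,6-trihydroxy-3-methylphenyl)butan-1-one
Conditions: AlCl3, PhNO2, 60 °C; aq HCl
Reagents that add atoms: none
Why: Friedel–Crafts C-acylation of the phloroglucinol, whose two free ring positions are equivalent, so a single mono-ketone should form.

Step 6
Reactants: 10 1-(2,4,6-trihydroxy-3-methylphenyl)butan-1-one
Product: 11 1-(2,6-dihydroxy-4-methoxy-3-methylphenyl)butan-1-one (aspidinol)
Conditions: Me2SO4 (1.0 equiv), K2CO3, acetone, rt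
Reagents that add atoms: dimethyl sulfate, COS(=O)(=O)OC
Why: Williamson O-methylation, which should go to the 4-hydroxyl because it is the only one not hydrogen-bonded to the ketone and is the most acidic.

Step 7
Reactants: 11 1-(2,6-dihydroxy-4-methoxy-3-methylphenyl)butan-1-one; 12 formaldehyde (used as paraformaldehyde); 13 2,2-dimethyl-1,3-dioxane-4,6-dione (Meldrum's acid)
Product: 14 8-butanoyl-7-hydroxy-5-methoxy-6-methyl-2-oxo-3,4-dihydro-2H-chromene-3-carboxylic acid (racemic)
Conditions: (CH2O)n, Et3N (10 mol %), MeCN, 40 °C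
Reagents that add atoms: none
Why: Three-component Knoevenagel/Michael/lactonisation, in which methylene Meldrum's acid is attacked by the single free ring carbon of 11 and the ortho-hydroxyl then opens the dioxanedione with loss of acetone, which should leave the malonyl unit as the ring-D lactone acid.

Step 8
Reactants: 14 8-butanoyl-7-hydroxy-5-methoxy-6-methyl-2-oxo-3,4-dihydro-2H-chromene-3-carboxylic acid
Product: 15 tert-butyldimethylsilyl 8-butanoyl-7-[(tert-butyldimethylsilyl)oxy]-5-methoxy-6-methyl-2-oxo-3,4-dihydro-2H-chromene-3-carboxylate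
Conditions: t-BuMe2SiCl (2.5 equiv), imidazole, DMF, rt; non-aqueous work-up
Reagents that add atoms: tert-butyl(chloro)dimethylsilane, CC(C)(C)[Si](C)(C)Cl
Why: Silylation of the remaining phenol and of the acid, which protects the phenol against the later ketene and gives the silyl ester needed for a neutral acid chloride synthesis.

Step 9
Reactants: 15 tert-butyldimethylsilyl 8-butanoyl-7-[(tert-butyldimethylsilyl)oxy]-5-methoxy-6-methyl-2-oxo-3,4-dihydro-2H-chromene-3-carboxylate
Product: 16 8-butanoyl-7-[(tert-butyldimethylsilyl)oxy]-5-methoxy-6-methyl-2-oxo-3,4-dihydro-2H-chromene-3-carbonyl chloride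
Conditions: (COCl)2, DMF (cat.), CH2Cl2, 0 °C → rt; used crude at once
Reagents that add atoms: oxalyl chloride, O=C(Cl)C(=O)Cl
Why: Silyl esters are converted directly into acid chlorides by the chloroiminium salt from (COCl)2 and DMF without free HCl, so the aryl silyl ether and the lactone should survive.

Step 10
Reactants: 7 (2S,3R)-3-methyl-2-(2-methylprop-1-en-1-yl)-6-propyl-2,3-dihydro-4H-pyran-4-one; 16 8-butanoyl-7-[(tert-butyldimethylsilyl)oxy]-5-methoxy-6-methyl-2-oxo-3,4-dihydro-2H-chromene-3-carbonyl chloride
Product: 20 (4R)-2-butanoyl-6-({3-butanoyl-4-[(tert-butyldimethylsilyl)oxy]-2-hydroxy-6-methoxy-5-methylphenyl}methyl)-3,5-dihydroxy-4-methyl-4-(3-methylbut-2-en-1-yl)cyclohexa-2,5-dien-1-one, via acylketene 17 (not isolated), via C-acylated dihydropyranone 18 (not isolated), via ring-opened triketo lactone 19 (not isolated)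
Conditions: 7, LiN(SiMe3)2 (1.0 equiv), THF, −78 °C, then MgBr2·OEt2; 16 + LiN(SiMe3)2 (1.0 equiv, THF, −78 °C, gives 17) added by cannula; then Pd(PPh3)4 (5 mol %), PhSiH3 (2 equiv), −78 → 45 °C; aq NH4Cl
Reagents that add atoms: none
Why: The enolate of 7, which can form only at the methyl-bearing carbon because the butanoyl carbonyl is locked as the ring-C enol ether, is C-acylated by acylketene 17 (from 16 by loss of HCl) to give 18; zerovalent palladium then ionises the allylic C–O bond of ring C with the vinylogous-acid oxygen as leaving group, PhSiH3 reduces the allyl fragment to the prenyl group of 19, and on warming the lactone enolate expels the ring-B phenoxide (E1cB) so that the freed 1,3-diketonate carbon closes ring A on the new acylketene. The closest known reaction types are the trans-selective C-functionalisation of 2-substituted 2,3-dihydro-4H-pyran-4-one enolates, C-acylation of enolates by ketenes and malonyl chlorides, palladium-catalysed hydride cleavage of allylic esters and ethers, and the Claisen cyclisation of 3,5,7-triketo esters to acylphloroglucinols. Ring A closes in a 6-exo mode (Dieckmann-type attack of the diketonate carbon on the ketene or lactone carbonyl carbon), while rings C and D are opened. The quaternary stereocentre is set in the first acylation by the neighbouring allylic C–O stereocentre of ring C: allylic 1,2-strain with the enolate methyl group forces the 2-methylprop-1-enyl group axial, the ketene adds to the opposite face, and loss of the relay centre leaves the R configuration. The step needs C- rather than O-acylation (magnesium counter-ion and a ketene electrophile), hydride delivery to the allyl terminus next to the quaternary carbon (it gives the trisubstituted alkene), and C- rather than O-closure of ring A (an enol lactone from O-attack cannot aromatise beside the quaternary carbon and should be funnelled to the stable trione enolate).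

Step 11
Reactants: 20 (4R)-2-butanoyl-6-({3-butanoyl-4-[(tert-butyldimethylsilyl)oxy]-2-hydroxy-6-methoxy-5-methylphenyl}methyl)-3,5-dihydroxy-4-methyl-4-(3-methylbut-2-en-1-yl)cyclohexa-2,5-dien-1-one
Product: 21 (4R)-2-butanoyl-6-[(3-butanoyl-2,4-dihydroxy-6-methoxy-5-methylphenyl)methyl]-3,5-dihydroxy-4-methyl-4-(3-methylbut-2-en-1-yl)cyclohexa-2,5-dien-1-one
Conditions: Bu4NF, AcOH, THF, 0 °C
Reagents that add atoms: none
Why: Fluoride cleavage of the aryl silyl ether, buffered with AcOH so that the methylene bridge should not suffer base-induced retro-Michael cleavage and the prenyl group is not exposed to strong acid.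

**Compound list**

1 | (4R)-4-benzyl-3-propanoyl-1,3-oxazolidin-2-one | CCC(=O)N1C(=O)OC[C@H]1Cc1ccccc1 | starting material
2 | 3-methylbut-2-enal | CC(C)=CC=O | starting material
3 | (4R)-4-benzyl-3-[(2R,3S)-3-hydroxy-2,5-dimethylhex-4-enoyl]-1,3-oxazolidin-2-one | CC(C)=C[C@H](O)[C@@H](C)C(=O)N1C(=O)OC[C@H]1Cc1ccccc1 | intermediate
4 | (2R,3S)-3-hydroxy-N-methoxy-N,2,5-trimethylhex-4-enamide | CC(C)=C[C@H](O)[C@@H](C)C(=O)N(C)OC | intermediate
5 | pent-1-yne | CCCC#C | starting material
6 | (4S,5R)-4-hydroxy-2,5-dimethylundec-2-en-7-yn-6-one | CCCC#CC(=O)[C@H](C)[C@@H](O)C=C(C)C | intermediate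
7 | (2S,3R)-3-methyl-2-(2-methylprop-1-en-1-yl)-6-propyl-2,3-dihydro-4H-pyran-4-one | CCCC1=CC(=O)[C@H](C)[C@H](C=C(C)C)O1 | intermediate
8 | 2-methylbenzene-1,3,5-triol | Cc1c(O)cc(O)cc1O | starting material
9 | butanoyl chloride | CCCC(=O)Cl | starting material
10 | 1-(2,4,6-trihydroxy-3-methylphenyl)butan-1-one | CCCC(=O)c1c(O)cc(O)c(C)c1O | intermediate
11 | 1-(2,6-dihydroxy-4-methoxy-3-methylphenyl)butan-1-one (aspidinol) | CCCC(=O)c1c(O)cc(OC)c(C)c1O | intermediate
12 | formaldehyde (used as paraformaldehyde) | C=O | starting material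
13 | 2,2-dimethyl-1,3-dioxane-4,6-dione (Meldrum's acid) | CC1(C)OC(=O)CC(=O)O1 | starting material
14 | 8-butanoyl-7-hydroxy-5-methoxy-6-methyl-2-oxo-3,4-dihydro-2H-chromene-3-carboxylic acid (racemic) | CCCC(=O)c1c(O)c(C)c(OC)c2c1OC(=O)C(C(=O)O)C2 | intermediate
15 | tert-butyldimethylsilyl 8-butanoyl-7-[(tert-butyldimethylsilyl)oxy]-5-methoxy-6-methyl-2-oxo-3,4-dihydro-2H-chromene-3-carboxylate | CCCC(=O)c1c(O[Si](C)(C)C(C)(C)C)c(C)c(OC)c2c1OC(=O)C(C(=O)O[Si](C)(C)C(C)(C)C)C2 | intermediate
16 | 8-butanoyl-7-[(tert-butyldimethylsilyl)oxy]-5-methoxy-6-methyl-2-oxo-3,4-dihydro-2H-chromene-3-carbonyl chloride | CCCC(=O)c1c(O[Si](C)(C)C(C)(C)C)c(C)c(OC)c2c1OC(=O)C(C(=O)Cl)C2 | intermediate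
17 | 8-butanoyl-7-[(tert-butyldimethylsilyl)oxy]-5-methoxy-6-methyl-3-(oxomethylidene)-3,4-dihydro-2H-chromen-2-one (acylketene) | CCCC(=O)c1c(O[Si](C)(C)C(C)(C)C)c(C)c(OC)c2c1OC(=O)C(=C=O)C2 | intermediate
18 | (2S,3S)-3-({8-butanoyl-7-[(tert-butyldimethylsilyl)oxy]-5-methoxy-6-methyl-2-oxo-3,4-dihydro-2H-chromen-3-yl}carbonyl)-3-methyl-2-(2-methylprop-1-en-1-yl)-6-propyl-2,3-dihydro-4H-pyran-4-one (epimers at the chromenone carbon) | CCCC1=CC(=O)[C@@](C)(C(=O)C2Cc3c(OC)c(C)c(O[Si](C)(C)C(C)(C)C)c(C(=O)CCC)c3OC2=O)[C@H](C=C(C)C)O1 | intermediate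
19 | 8-butanoyl-7-[(tert-butyldimethylsilyl)oxy]-5-methoxy-6-methyl-3-[(2S)-2-methyl-2-(3-methylbut-2-en-1-yl)-3,5-dioxooctanoyl]-3,4-dihydro-2H-chromen-2-one (epimers at the chromenone carbon) | CCCC(=O)CC(=O)[C@](C)(CC=C(C)C)C(=O)C1Cc2c(OC)c(C)c(O[Si](C)(C)C(C)(C)C)c(C(=O)CCC)c2OC1=O | intermediate
20 | (4R)-2-butanoyl-6-({3-butanoyl-4-[(tert-butyldimethylsilyl)oxy]-2-hydroxy-6-methoxy-5-methylphenyl}methyl)-3,5-dihydroxy-4-methyl-4-(3-methylbut-2-en-1-yl)cyclohexa-2,5-dien-1-one | CCCC(=O)C1=C(O)[C@](C)(CC=C(C)C)C(O)=C(Cc2c(O)c(C(=O)CCC)c(O[Si](C)(C)C(C)(C)C)c(C)c2OC)C1=O | intermediate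
21 | (4R)-2-butanoyl-6-[(3-butanoyl-2,4-dihydroxy-6-methoxy-5-methylphenyl)methyl]-3,5-dihydroxy-4-methyl-4-(3-methylbut-2-en-1-yl)cyclohexa-2,5-dien-1-one | CCCC(=O)C1=C(O)[C@](C)(CC=C(C)C)C(O)=C(Cc2c(O)c(C(=O)CCC)c(O)c(C)c2OC)C1=O | target

**Step count and risks**

Total step count: 11. Longest linear sequence: 7 steps (steps 5, 6, 7, 8, 9, 10, 11).

Steps most likely to fail:

1. Step 10. The cascade could be diverted by O-acylation of the enolate instead of C-acylation, by hydride delivery to the wrong allyl terminus, or by palladium-mediated C-allylation by the pendant enolates. The fallback builds ring A first and installs the methylene bridge last; it sets out from 10 and 11 and comes back to the route at 21. Alkylative dearomatisation of 10 at its methyl-bearing ring carbon (3-methylbut-2-enyl bromide, NaOMe, MeOH, 0 °C) should give racemic 2-butanoyl-3,5-dihydroxy-4-methyl-4-(3-methylbut-2-en-1-yl)cyclohexa-2,5-dien-1-one F1. Its (4R)-enantiomer F2 would be taken by preparative chromatography on a chiral stationary phase. Aminomethylation of 11 at its only free ring position (Me2N=CH2 iodide, CH2Cl2) should give the Mannich base 1-{3-[(dimethylamino)methyl]-2,6-dihydroxy-4-methoxy-5-methylphenyl}butan-1-one F3. Heating F2 with F3 (toluene, 90 °C) should give 21 by loss of dimethylamine, ortho-quinone methide formation and Michael addition of the free ring carbon of F2.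

2. Step 7. Formaldehyde could be arylated twice (diarylmethane formation), or the malonic half-ester could decarboxylate. The fallback is stepwise; it sets out from 11 and comes back at 14. Vilsmeier–Haack formylation (POCl3, DMF) should give 3-butanoyl-2,4-dihydroxy-6-methoxy-5-methylbenzaldehyde F4. Knoevenagel condensation and lactonisation with 13 (piperidinium acetate, EtOH, rt) should give 8-butanoyl-7-hydroxy-5-methoxy-6-methyl-2-oxo-2H-chromene-3-carboxylic acid F5. Hydrogenation of its ring double bond (H2, 1 atm, Pd/C, EtOAc) should give 14.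

3. Step 4. The allylic alcohol could ionise, or the alkene could take part in an enyne cyclisation under the π-acid catalyst, or closure could go 5-exo. The fallback replaces the ynone by a diketone; it sets out from 4 and comes back at 7. Acylation of the lithium enolate of pentan-2-one (LiN(i-Pr)2, THF, −78 °C, excess) by Weinreb amide 4 should give (7R,8S)-8-hydroxy-7,10-dimethylundec-9-ene-4,6-dione F6. Cyclodehydration (pyridinium p-toluenesulfonate, benzene, 4 Å molecular sieves, rt) should give 7.

**Further compounds**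

F1 | step 10 | racemic 2-butanoyl-3,5-dihydroxy-4-methyl-4-(3-methylbut-2-en-1-yl)cyclohexa-2,5-dien-1-one | CCCC(=O)C1=C(O)C(C)(CC=C(C)C)C(O)=CC1=O
F2 | step 10 | (4R)-2-butanoyl-3,5-dihydroxy-4-methyl-4-(3-methylbut-2-en-1-yl)cyclohexa-2,5-dien-1-one | CCCC(=O)C1=C(O)[C@](C)(CC=C(C)C)C(O)=CC1=O
F3 | step 10 | 1-{3-[(dimethylamino)methyl]-2,6-dihydroxy-4-methoxy-5-methylphenyl}butan-1-one | CCCC(=O)c1c(O)c(CN(C)C)c(OC)c(C)c1O
F4 | step 7 | 3-butanoyl-2,4-dihydroxy-6-methoxy-5-methylbenzaldehyde | CCCC(=O)c1c(O)c(C=O)c(OC)c(C)c1O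
F5 | step 7 | 8-butanoyl-7-hydroxy-5-methoxy-6-methyl-2-oxo-2H-chromene-3-carboxylic acid | CCCC(=O)c1c(O)c(C)c(OC)c2c1OC(=O)C(C(=O)O)=C2
F6 | step 4 | (7R,8S)-8-hydroxy-7,10-dimethylundec-9-ene-4,6-dione | CCCC(=O)CC(=O)[C@H](C)[C@@H](O)C=C(C)C
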